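**Plan**

- Target read as a tetramer (units 1 to 4 from the top; every unit 2R,3R, every interflavan bond 3,4-trans).
- Retrosynthetic cuts, in order: the gallate ester C–O; the C4–C4a bond of unit 1 (ring C of unit 1 opened to a benzylic carbinol that carries the future ring A as a 3,5-dioxygenated phenyl ether); the C4(unit 1)–C8(unit 2) bond (aryllithium plus aldehyde); then the 4β→8 bonds between units 2/3 and units 3/4.
- Forward: unit 3 is coupled to unit 4, 8-bromo unit 2 is added (bromo trimer), the bromine is turned into the C8–C4 bond, ring C of unit 1 is closed onto C4, then esterification and hydrogenolysis.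
- Enabling feature: C4 of unit 1 sits on C8 of ring A of unit 2, ortho to the oxygens on C7 and C8a and para to the oxygen on C5, so its carbinol ionises to a quinone-methide-like cation; C4a of the future ring A of unit 1 is ortho/para to three oxygens and six atoms away.
- Stereochemistry: C2/C3 of units 2–4 from natural (−)-epigallocatechin and (−)-epicatechin; the two lower C4 centres by attack anti to the C3 oxygen; C2/C3 of unit 1 from an Evans syn glycolate aldol; C4 of unit 1 in the ring closure, anti to the C3 benzyloxy group.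

Key step: step 17

Remark: compounds 1, 4, 12, 13, 15, 19 and 27 are taken as commercial; flavan numbering is used within each unit; carbinol 24 is carried on as both epimers at the new carbinol carbon, because that centre becomes planar in step 17.

**Route**

Step 1
Reactants: 1 (−)-epicatechin
Product: 2 5,7,3',4'-tetra-O-benzyl-(−)-epicatechin
Conditions: BnBr (4.4 equiv), K2CO3, DMF, 0 °C → rt
Reagents that add atoms: benzyl bromide, BrCc1ccccc1
Why: Williamson etherification with a weak base should alkylate the four phenols but not the secondary 3-OH and should not open ring C, so C2 and C3 keep the natural 2R,3R configuration.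

Step 2
Reactants: 2 5,7,3',4'-tetra-O-benzyl-(−)-epicatechin
Product: 3 3,5,7,3',4'-penta-O-benzyl-(−)-epicatechin
Conditions: NaH, BnBr, n-Bu4NI (cat.), THF, 0 °C → rt
Reagents that add atoms: benzyl bromide, BrCc1ccccc1
Why: Williamson etherification of the C3 alkoxide masks O3 of unit 4 until the final hydrogenolysis, so that only one hydroxyl is free when the gallate is introduced.

Step 3
Reactants: 4 (−)-epigallocatechin
Product: 5 5,7,3',4',5'-penta-O-benzyl-(−)-epigallocatechin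
Conditions: BnBr (5.5 equiv), K2CO3, DMF, Ar, 0 °C → rt
Reagents that add atoms: benzyl bromide, BrCc1ccccc1
Why: Williamson etherification of the five phenols under weak base and inert gas should leave the 3-OH and the 2R,3R centres untouched.

Step 4
Reactants: 5 5,7,3',4',5'-penta-O-benzyl-(−)-epigallocatechin
Product: 6 (2R,3R,4S)-5,7-bis(benzyloxy)-4-(2-ethoxyethoxy)-2-[3,4,5-tris(benzyloxy)phenyl]chroman-3-ol (4β ether, 3,4-trans)
Conditions: DDQ (2 equiv), HOCH2CH2OEt (5 equiv), CH2Cl2, rt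
Reagents that add atoms: 2-ethoxyethanol, CCOCCO
Why: DDQ benzylic oxidation abstracts hydride from C4 (activated by the oxygens on C5, C7 and C8a) and the alcohol is captured anti to the C3 hydroxyl, which installs a C4 leaving group with 3,4-trans configuration.

Step 5
Reactants: 6 4β-(2-ethoxyethoxy) electrophile; 3 3,5,7,3',4'-penta-O-benzyl-(−)-epicatechin
Product: 7 dimer 5,7,3',4',5'-penta-O-benzylepigallocatechin-(4β→8)-3,5,7,3',4'-penta-O-benzylepicatechin (3-OH of the upper unit free)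
Conditions: 3 (4 equiv), TMSOTf (10 mol %), CH2Cl2, −78 °C; aq. NaHCO3
Reagents that add atoms: none
Why: Lewis-acid-mediated SN1-type Friedel–Crafts coupling at C4: ionisation of the 4-alkoxy group and attack of C8 of 3 anti to the axial C3 oxygen should give the 3,4-trans (4β) bond, the excess of 3 suppressing self-condensation of 6.

Step 6
Reactants: 5 5,7,3',4',5'-penta-O-benzyl-(−)-epigallocatechin
Product: 8 3,5,7,3',4',5'-hexa-O-benzyl-(−)-epigallocatechin
Conditions: NaH, BnBr, n-Bu4NI (cat.), THF, 0 °C → rt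
Reagents that add atoms: benzyl bromide, BrCc1ccccc1
Why: Williamson etherification of the C3 alkoxide masks O3 of unit 2 with a group that survives organolithium and Lewis acid steps and leaves in the last step.

Step 7
Reactants: 8 3,5,7,3',4',5'-hexa-O-benzyl-(−)-epigallocatechin
Product: 9 8-bromo-3,5,7,3',4',5'-hexa-O-benzyl-(−)-epigallocatechin
Conditions: NBS (1.05 equiv), CH2Cl2, −78 °C → rt
Reagents that add atoms: N-bromosuccinimide, O=C1CCC(=O)N1Br
Why: electrophilic aromatic bromination should go to C8, the most reactive position of the benzylated ring A (C6 lies between two benzyloxy groups), and the bromine later blocks self-coupling and serves as the lithiation handle.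

Step 8
Reactants: 9 8-bromo-3,5,7,3',4',5'-hexa-O-benzyl-(−)-epigallocatechin
Product: 10 (2R,3R,4S)-8-bromo-3,5,7-tris(benzyloxy)-4-(2-ethoxyethoxy)-2-[3,4,5-tris(benzyloxy)phenyl]chromane (4β ether, 3,4-trans)
Conditions: DDQ (2 equiv), HOCH2CH2OEt (5 equiv), CH2Cl2, rt
Reagents that add atoms: 2-ethoxyethanol, CCOCCO
Why: DDQ benzylic oxidation at C4 with capture of the alcohol anti to the C3 benzyloxy group, as in step 4, the plain benzyl ethers and the aryl bromide being inert to DDQ.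

Step 9
Reactants: 10 8-bromo 4β-(2-ethoxyethoxy) electrophile; 7 dimer
Product: 11 bromo trimer 8-bromo-3,5,7,3',4',5'-hexa-O-benzylepigallocatechin-(4β→8)-5,7,3',4',5'-penta-O-benzylepigallocatechin-(4β→8)-3,5,7,3',4'-penta-O-benzylepicatechin (3-OH of the middle unit free)
Conditions: 7 (1.3 equiv), TMSOTf (10 mol %), CH2Cl2, −78 °C; aq. NaHCO3
Reagents that add atoms: none
Why: the same SN1-type Friedel–Crafts C4 coupling: the C8 bromine of 10 prevents self-condensation, the free C8 of the upper unit of 7 is the most nucleophilic open position (both C6 sites lie between two benzyloxy groups), and attack anti to the C3 benzyloxy group sets the 4β configuration.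

Step 10
Reactants: 12 (S)-4-benzyloxazolidin-2-one; 13 (benzyloxy)acetyl chloride
Product: 14 (S)-4-benzyl-3-[(benzyloxy)acetyl]oxazolidin-2-one
Conditions: n-BuLi, THF, −78 °C; then 13, −78 → 0 °C
Reagents that add atoms: none
Why: N-acylation of the lithiated oxazolidinone is the standard loading of an Evans auxiliary.

Step 11
Reactants: 14 (S)-4-benzyl-3-[(benzyloxy)acetyl]oxazolidin-2-one; 15 3,4,5-tris(benzyloxy)benzaldehyde
Product: 17 (S)-4-benzyl-3-[(2S,3R)-2-(benzyloxy)-3-hydroxy-3-[3,4,5-tris(benzyloxy)phenyl]propanoyl]oxazolidin-2-one, via Z-dibutylboron enolate 16 (not isolated)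
Conditions: Bu2BOTf, Et3N, CH2Cl2, −78 → 0 °C; 15, −78 → 0 °C; then pH 7 buffer, MeOH, H2O2
Reagents that add atoms: none
Why: Evans boron aldol reaction: the Z-enolate 16 should react through a Zimmerman–Traxler chair on the face away from the auxiliary benzyl group, setting the syn 2S (benzyloxy) and 3R (hydroxy) centres that become C3 and C2 of unit 1.

Step 12
Reactants: 17 syn aldol imide
Product: 18 (2S,3R)-2-(benzyloxy)-3-hydroxy-N-methoxy-N-methyl-3-[3,4,5-tris(benzyloxy)phenyl]propanamide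
Conditions: Me(MeO)NH, AlMe3, CH2Cl2, −20 → 0 °C; aq. potassium sodium tartrate
Reagents that add atoms: N,O-dimethylhydroxylamine, CNOC
Why: Weinreb aminolysis of the imide by the dimethylaluminium amide, assisted by the free β-hydroxyl, should remove the auxiliary without touching either stereocentre.

Step 13
Reactants: 19 5-bromoresorcinol
Product: 20 1-bromo-3,5-bis(benzyloxy)benzene
Conditions: BnBr (2.2 equiv), K2CO3, DMF, rt
Reagents that add atoms: benzyl bromide, BrCc1ccccc1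
Why: Williamson etherification of both phenols gives the aryl bromide that will become ring A of unit 1.

Step 14
Reactants: 18 β-hydroxy Weinreb amide; 20 1-bromo-3,5-bis(benzyloxy)benzene
Product: 21 (2S,3R)-2-(benzyloxy)-3-[3,5-bis(benzyloxy)phenoxy]-N-methoxy-N-methyl-3-[3,4,5-tris(benzyloxy)phenyl]propanamide
Conditions: 20 (1.5 equiv), [Pd(allyl)Cl]2 (2.5 mol %), RockPhos (6 mol %), Cs2CO3, toluene, 90 °C
Reagents that add atoms: none
Why: Buchwald–Hartwig-type palladium-catalysed C–O coupling of a secondary alcohol with an aryl bromide forms the O–C(aryl) bond, so the benzylic carbon (future C2 of unit 1) keeps its 3R configuration, and the carbonate base limits retro-aldol cleavage.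

Step 15
Reactants: 21 aryl ether Weinreb amide
Product: 22 (2S,3R)-2-(benzyloxy)-3-[3,5-bis(benzyloxy)phenoxy]-3-[3,4,5-tris(benzyloxy)phenyl]propanal
Conditions: i-Bu2AlH, THF, −78 °C; aq. potassium sodium tartrate; used at once
Reagents that add atoms: none
Why: Weinreb amide reduction stops at the aldehyde oxidation level, and the cold, near-neutral work-up should avoid epimerisation at the α-carbon and β-elimination of the aryloxide.

Step 16
Reactants: 11 bromo trimer; 22 aldehyde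
Product: 24 trimer carbinol (bromine of 11 replaced by the 1-hydroxypropyl chain of 22; both epimers at the carbinol carbon), via C8-lithiated trimer lithium alkoxide 23 (not isolated)
Conditions: t-BuLi (3.1 equiv), THF, −78 °C; then 22 (1.5 equiv), −78 → −40 °C; H2O
Reagents that add atoms: none
Why: deprotonation of the single hydroxyl and bromine–lithium exchange should give aryllithium 23 regiospecifically at C8 of unit 2, whose 1,2-addition to 22 forms the C8–C4 bond; the configuration of the new carbinol does not matter because step 17 planarises it.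

Step 17
Reactants: 24 trimer carbinol
Product: 26 protected tetramer alcohol (units 1 to 4 joined 4β→8; one free hydroxyl at C3 of unit 3), via benzylic cation 25 (not isolated)
Conditions: BF3·OEt2 (20 mol %), 4 Å molecular sieves, CH2Cl2 (0.002 M), −78 → −30 °C; aq. NaHCO3
Reagents that add atoms: none
Why: BF3·OEt2 should ionise the carbinol to cation 25, in which C4 of the nascent unit 1 is benzylic to ring A of unit 2 and stabilised by its oxygens on C7 and C8a (ortho) and C5 (para), so that it forms far faster than any cation from the C2 aryl ether or the benzyl ethers; the closest known reaction type is the intramolecular Friedel–Crafts cycloalkylation of 3-aryloxy-1-arylpropan-1-ols to 4-arylchromans. The pendant 3,5-bis(benzyloxy)phenoxy ring attacks through the carbon ortho to its ether oxygen (ortho, ortho and para to three oxygens) and closes the pyran ring C of unit 1 in a six-membered closure that is exo to the quinone-methide-type C4=C8 π bond of the cation (6-exo-trig), the arene π bond lying inside the new ring. The only new stereocentre, C4 of unit 1, is controlled by the adjacent C3 centre: in the half-chair transition state the C2 aryl group is equatorial, the C3 benzyloxy group axial, and the bulky unit 2 aryl group takes the pseudo-axial position anti to the C3 oxygen to avoid peri strain with the C5 benzyloxy group, which should give the 3,4-trans (4β) bond. Both carbinol epimers converge on the same planar cation, so the step is stereoconvergent. The step needs six-ring closure by the phloroglucinol-type ring to win over five-ring (indane) closure by the less nucleophilic pyrogallol ring on C2, over loss of the C3 proton and over intermolecular alkylation, which the higher nucleophilicity of the 1,3,5-trioxygenated ring, high dilution and low temperature should secure.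

Step 18
Reactants: 26 protected tetramer alcohol; 27 3,4,5-tris(benzyloxy)benzoic acid
Product: 28 pentacosa-O-benzyl target (26 acylated at O3 of unit 3 with the 3,4,5-tris(benzyloxy)benzoyl group)
Conditions: 27 (3 equiv), DCC, DMAP (cat.), CH2Cl2, rt
Reagents that add atoms: none
Why: Steglich esterification; 26 has a single free hydroxyl, so the galloyl group can only go to O3 of unit 3, with retention at C3.

Step 19
Reactants: 28 pentacosa-O-benzyl target
Product: 29 target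
Conditions: H2 (1 atm), Pd(OH)2/C, THF/MeOH/H2O, rt; filtration, freeze-drying
Reagents that add atoms: none
Why: hydrogenolysis over Pd(OH)2/C under neutral conditions should cleave all 25 benzyl ethers (22 aryl, 3 alkyl) while the gallate ester, the interflavan bonds and all stereocentres stay intact.

**Compound list**

1 | (−)-epicatechin | O[C@@H]1Cc2c(O)cc(O)cc2O[C@@H]1c1ccc(O)c(O)c1 | starting material
2 | 5,7,3',4'-tetra-O-benzyl-(−)-epicatechin | O[C@@H]1Cc2c(OCc3ccccc3)cc(OCc3ccccc3)cc2O[C@@H]1c1ccc(OCc2ccccc2)c(OCc2ccccc2)c1 | intermediate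
3 | 3,5,7,3',4'-penta-O-benzyl-(−)-epicatechin | c1ccccc1CO[C@@H]1Cc2c(OCc3ccccc3)cc(OCc3ccccc3)cc2O[C@@H]1c1ccc(OCc2ccccc2)c(OCc2ccccc2)c1 | intermediate
4 | (−)-epigallocatechin | O[C@@H]1Cc2c(O)cc(O)cc2O[C@@H]1c1cc(O)c(O)c(O)c1 | starting material
5 | 5,7,3',4',5'-penta-O-benzyl-(−)-epigallocatechin | O[C@@H]1Cc2c(OCc3ccccc3)cc(OCc3ccccc3)cc2O[C@@H]1c1cc(OCc2ccccc2)c(OCc2ccccc2)c(OCc2ccccc2)c1 | intermediate
6 | (2R,3R,4S)-5,7-bis(benzyloxy)-4-(2-ethoxyethoxy)-2-[3,4,5-tris(benzyloxy)phenyl]chroman-3-ol | O[C@@H]1[C@@H](OCCOCC)c2c(OCc3ccccc3)cc(OCc3ccccc3)cc2O[C@@H]1c1cc(OCc2ccccc2)c(OCc2ccccc2)c(OCc2ccccc2)c1 | intermediate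
7 | dimer, penta-O-benzylepigallocatechin-(4β→8)-penta-O-benzylepicatechin, upper 3-OH free | O[C@@H]1[C@@H](c2c(OCc7ccccc7)cc(OCc7ccccc7)c3c2O[C@H](c2ccc(OCc7ccccc7)c(OCc7ccccc7)c2)[C@H](OCc7ccccc7)C3)c2c(OCc7ccccc7)cc(OCc7ccccc7)cc2O[C@@H]1c1cc(OCc7ccccc7)c(OCc7ccccc7)c(OCc7ccccc7)c1 | intermediate
8 | 3,5,7,3',4',5'-hexa-O-benzyl-(−)-epigallocatechin | c1ccccc1CO[C@@H]1Cc2c(OCc3ccccc3)cc(OCc3ccccc3)cc2O[C@@H]1c1cc(OCc2ccccc2)c(OCc2ccccc2)c(OCc2ccccc2)c1 | intermediate
9 | 8-bromo-3,5,7,3',4',5'-hexa-O-benzyl-(−)-epigallocatechin | c1ccccc1CO[C@@H]1Cc2c(OCc3ccccc3)cc(OCc3ccccc3)c(Br)c2O[C@@H]1c1cc(OCc2ccccc2)c(OCc2ccccc2)c(OCc2ccccc2)c1 | intermediate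
10 | (2R,3R,4S)-8-bromo-3,5,7-tris(benzyloxy)-4-(2-ethoxyethoxy)-2-[3,4,5-tris(benzyloxy)phenyl]chromane | c1ccccc1CO[C@@H]1[C@@H](OCCOCC)c2c(OCc3ccccc3)cc(OCc3ccccc3)c(Br)c2O[C@@H]1c1cc(OCc2ccccc2)c(OCc2ccccc2)c(OCc2ccccc2)c1 | intermediate
11 | bromo trimer, 8-bromo-hexa-O-benzylepigallocatechin-(4β→8)-penta-O-benzylepigallocatechin-(4β→8)-penta-O-benzylepicatechin, middle 3-OH free | O[C@@H]1[C@@H](c2c(OCc7ccccc7)cc(OCc7ccccc7)c3c2O[C@H](c2ccc(OCc7ccccc7)c(OCc7ccccc7)c2)[C@H](OCc7ccccc7)C3)c2c(OCc7ccccc7)cc(OCc7ccccc7)c([C@H]3c4c(OCc7ccccc7)cc(OCc7ccccc7)c(Br)c4O[C@H](c4cc(OCc7ccccc7)c(OCc7ccccc7)c(OCc7ccccc7)c4)[C@@H]3OCc7ccccc7)c2O[C@@H]1c1cc(OCc7ccccc7)c(OCc7ccccc7)c(OCc7ccccc7)c1 | intermediate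
12 | (S)-4-benzyloxazolidin-2-one | O=C1OC[C@H](Cc2ccccc2)N1 | starting material
13 | (benzyloxy)acetyl chloride | O=C(Cl)COCc1ccccc1 | starting material
14 | (S)-4-benzyl-3-[(benzyloxy)acetyl]oxazolidin-2-one | O=C1OC[C@H](Cc2ccccc2)N1C(=O)COCc1ccccc1 | intermediate
15 | 3,4,5-tris(benzyloxy)benzaldehyde | O=Cc1cc(OCc2ccccc2)c(OCc2ccccc2)c(OCc2ccccc2)c1 | starting material
16 | Z-dibutylboron enolate of 14 | O=C1OC[C@H](Cc2ccccc2)N1/C(OB(CCCC)CCCC)=C/OCc1ccccc1 | intermediate (not isolated)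
17 | (S)-4-benzyl-3-[(2S,3R)-2-(benzyloxy)-3-hydroxy-3-[3,4,5-tris(benzyloxy)phenyl]propanoyl]oxazolidin-2-one | O=C1OC[C@H](Cc2ccccc2)N1C(=O)[C@@H](OCc1ccccc1)[C@H](O)c1cc(OCc2ccccc2)c(OCc2ccccc2)c(OCc2ccccc2)c1 | intermediate
18 | (2S,3R)-2-(benzyloxy)-3-hydroxy-N-methoxy-N-methyl-3-[3,4,5-tris(benzyloxy)phenyl]propanamide | CON(C)C(=O)[C@@H](OCc1ccccc1)[C@H](O)c1cc(OCc2ccccc2)c(OCc2ccccc2)c(OCc2ccccc2)c1 | intermediate
19 | 5-bromoresorcinol | Oc1cc(O)cc(Br)c1 | starting material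
20 | 1-bromo-3,5-bis(benzyloxy)benzene | Brc1cc(OCc2ccccc2)cc(OCc2ccccc2)c1 | intermediate
21 | (2S,3R)-2-(benzyloxy)-3-[3,5-bis(benzyloxy)phenoxy]-N-methoxy-N-methyl-3-[3,4,5-tris(benzyloxy)phenyl]propanamide | CON(C)C(=O)[C@@H](OCc1ccccc1)[C@H](Oc1cc(OCc2ccccc2)cc(OCc2ccccc2)c1)c1cc(OCc2ccccc2)c(OCc2ccccc2)c(OCc2ccccc2)c1 | intermediate
22 | (2S,3R)-2-(benzyloxy)-3-[3,5-bis(benzyloxy)phenoxy]-3-[3,4,5-tris(benzyloxy)phenyl]propanal | O=C[C@@H](OCc1ccccc1)[C@H](Oc1cc(OCc2ccccc2)cc(OCc2ccccc2)c1)c1cc(OCc2ccccc2)c(OCc2ccccc2)c(OCc2ccccc2)c1 | intermediate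
23 | C8-lithiated trimer lithium alkoxide (from 11) | [Li]O[C@@H]1[C@@H](c2c(OCc7ccccc7)cc(OCc7ccccc7)c3c2O[C@H](c2ccc(OCc7ccccc7)c(OCc7ccccc7)c2)[C@H](OCc7ccccc7)C3)c2c(OCc7ccccc7)cc(OCc7ccccc7)c([C@H]3c4c(OCc7ccccc7)cc(OCc7ccccc7)c([Li])c4O[C@H](c4cc(OCc7ccccc7)c(OCc7ccccc7)c(OCc7ccccc7)c4)[C@@H]3OCc7ccccc7)c2O[C@@H]1c1cc(OCc7ccccc7)c(OCc7ccccc7)c(OCc7ccccc7)c1 | intermediate (not isolated)
24 | trimer carbinol, C8 of unit 2 bonded to the CH(OH) carbon of the chain from 22, both carbinol epimers | O[C@@H]1[C@@H](c2c(OCc7ccccc7)cc(OCc7ccccc7)c3c2O[C@H](c2ccc(OCc7ccccc7)c(OCc7ccccc7)c2)[C@H](OCc7ccccc7)C3)c2c(OCc7ccccc7)cc(OCc7ccccc7)c([C@H]3c4c(OCc7ccccc7)cc(OCc7ccccc7)c(C(O)[C@@H](OCc7ccccc7)[C@H](Oc5cc(OCc7ccccc7)cc(OCc7ccccc7)c5)c5cc(OCc7ccccc7)c(OCc7ccccc7)c(OCc7ccccc7)c5)c4O[C@H](c4cc(OCc7ccccc7)c(OCc7ccccc7)c(OCc7ccccc7)c4)[C@@H]3OCc7ccccc7)c2O[C@@H]1c1cc(OCc7ccccc7)c(OCc7ccccc7)c(OCc7ccccc7)c1 | intermediate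
25 | benzylic cation at C4 of nascent unit 1 | O[C@@H]1[C@@H](c2c(OCc7ccccc7)cc(OCc7ccccc7)c3c2O[C@H](c2ccc(OCc7ccccc7)c(OCc7ccccc7)c2)[C@H](OCc7ccccc7)C3)c2c(OCc7ccccc7)cc(OCc7ccccc7)c([C@H]3c4c(OCc7ccccc7)cc(OCc7ccccc7)c([CH+][C@@H](OCc7ccccc7)[C@H](Oc5cc(OCc7ccccc7)cc(OCc7ccccc7)c5)c5cc(OCc7ccccc7)c(OCc7ccccc7)c(OCc7ccccc7)c5)c4O[C@H](c4cc(OCc7ccccc7)c(OCc7ccccc7)c(OCc7ccccc7)c4)[C@@H]3OCc7ccccc7)c2O[C@@H]1c1cc(OCc7ccccc7)c(OCc7ccccc7)c(OCc7ccccc7)c1 | intermediate (not isolated)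
26 | protected tetramer alcohol, 3-OH of unit 3 free | O[C@@H]1[C@@H](c2c(OCc7ccccc7)cc(OCc7ccccc7)c3c2O[C@H](c2ccc(OCc7ccccc7)c(OCc7ccccc7)c2)[C@H](OCc7ccccc7)C3)c2c(OCc7ccccc7)cc(OCc7ccccc7)c([C@H]3c4c(OCc7ccccc7)cc(OCc7ccccc7)c([C@H]5c6c(OCc7ccccc7)cc(OCc7ccccc7)cc6O[C@H](c6cc(OCc7ccccc7)c(OCc7ccccc7)c(OCc7ccccc7)c6)[C@@H]5OCc7ccccc7)c4O[C@H](c4cc(OCc7ccccc7)c(OCc7ccccc7)c(OCc7ccccc7)c4)[C@@H]3OCc7ccccc7)c2O[C@@H]1c1cc(OCc7ccccc7)c(OCc7ccccc7)c(OCc7ccccc7)c1 | intermediate
27 | 3,4,5-tris(benzyloxy)benzoic acid | OC(=O)c1cc(OCc2ccccc2)c(OCc2ccccc2)c(OCc2ccccc2)c1 | starting material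
28 | pentacosa-O-benzyl target | O=C(O[C@@H]1[C@@H](c2c(OCc7ccccc7)cc(OCc7ccccc7)c3c2O[C@H](c2ccc(OCc7ccccc7)c(OCc7ccccc7)c2)[C@H](OCc7ccccc7)C3)c2c(OCc7ccccc7)cc(OCc7ccccc7)c([C@H]3c4c(OCc7ccccc7)cc(OCc7ccccc7)c([C@H]5c6c(OCc7ccccc7)cc(OCc7ccccc7)cc6O[C@H](c6cc(OCc7ccccc7)c(OCc7ccccc7)c(OCc7ccccc7)c6)[C@@H]5OCc7ccccc7)c4O[C@H](c4cc(OCc7ccccc7)c(OCc7ccccc7)c(OCc7ccccc7)c4)[C@@H]3OCc7ccccc7)c2O[C@@H]1c1cc(OCc7ccccc7)c(OCc7ccccc7)c(OCc7ccccc7)c1)c1cc(OCc7ccccc7)c(OCc7ccccc7)c(OCc7ccccc7)c1 | intermediate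
29 | target | O=C(O[C@@H]1[C@@H](c2c(O)cc(O)c3c2O[C@H](c2ccc(O)c(O)c2)[C@H](O)C3)c2c(O)cc(O)c([C@H]3c4c(O)cc(O)c([C@H]5c6c(O)cc(O)cc6O[C@H](c6cc(O)c(O)c(O)c6)[C@@H]5O)c4O[C@H](c4cc(O)c(O)c(O)c4)[C@@H]3O)c2O[C@@H]1c1cc(O)c(O)c(O)c1)c1cc(O)c(O)c(O)c1 | target

**Count and risks**

Total step count: 19. Longest linear sequence: 9 steps (12 → 14 → 17 → 18 → 21 → 22 → 24 → 26 → 28 → 29; the line 4 → 5 → 8 → 9 → 10 → 11 → 24 → 26 → 28 → 29 is equally long).

Steps most likely to fail: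

Step 14. The palladium alkoxide of this hindered secondary benzylic alcohol may undergo β-hydride elimination to the aryl ketone, the β-hydroxy amide may suffer retro-aldol cleavage, or the catalyst may not turn over. Fallback: the ether is formed at the benzylic carbon by double inversion instead of at the aryl carbon. It sets out from 18. Mitsunobu esterification with 4-nitrobenzoic acid (PPh3, DIAD, THF) should invert C3 to the (2S,3S) 4-nitrobenzoate F1. Methanolysis (K2CO3, MeOH, 0 °C) should give the (2S,3S) anti alcohol F2. A second Mitsunobu reaction with 3,5-bis(benzyloxy)phenol should invert C3 again and comes back to the route at 21.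

Step 17. Facial selectivity at C4 may be poor, or the cation may be diverted to proton loss from C3 or to five-ring closure by the pyrogallol ring. Fallback: conventional polarity, with the interflavan bond made last. It sets out from 22 and 11. Aldehyde 22 is cyclised with Me2AlCl (CH2Cl2, −78 °C; intramolecular Friedel–Crafts hydroxyalkylation) to the 4-hydroxyflavan F3. Trimer 11 is debrominated (t-BuLi, THF, −78 °C, then MeOH) to the debrominated trimer F4. TMSOTf-mediated coupling of F3 with F4 at −78 °C (ionisation of the 4-hydroxyl, attack of C8 of unit 2 anti to the C3 benzyloxy group) comes back to the route at 26.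

Step 16. The hindered aryllithium may act as a base, so that enolisation of the aldehyde and β-elimination of the aryloxide compete with addition. Fallback: acylation followed by reduction. It sets out from 11 and 21. Aryllithium 23 is generated as in step 16 and acylated with the Weinreb amide 21 to the aryl ketone F5. LiAlH4 (THF, −40 °C) should reduce F5 to the carbinol, which comes back to the route at 24.

**Further compounds**

F1 | step 14 | (1S,2S)-2-(benzyloxy)-3-[methoxy(methyl)amino]-3-oxo-1-[3,4,5-tris(benzyloxy)phenyl]propyl 4-nitrobenzoate | CON(C)C(=O)[C@@H](OCc1ccccc1)[C@@H](OC(=O)c1ccc(cc1)[N+](=O)[O-])c1cc(OCc2ccccc2)c(OCc2ccccc2)c(OCc2ccccc2)c1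
F2 | step 14 | (2S,3S)-2-(benzyloxy)-3-hydroxy-N-methoxy-N-methyl-3-[3,4,5-tris(benzyloxy)phenyl]propanamide | CON(C)C(=O)[C@@H](OCc1ccccc1)[C@@H](O)c1cc(OCc2ccccc2)c(OCc2ccccc2)c(OCc2ccccc2)c1
F3 | step 17 | (2R,3R)-3,5,7-tris(benzyloxy)-2-[3,4,5-tris(benzyloxy)phenyl]chroman-4-ol, both C4 epimers | OC1c2c(OCc7ccccc7)cc(OCc7ccccc7)cc2O[C@H](c2cc(OCc7ccccc7)c(OCc7ccccc7)c(OCc7ccccc7)c2)[C@@H]1OCc7ccccc7
F4 | step 17 | debrominated trimer, hexa-O-benzylepigallocatechin-(4β→8)-penta-O-benzylepigallocatechin-(4β→8)-penta-O-benzylepicatechin | O[C@@H]1[C@@H](c2c(OCc7ccccc7)cc(OCc7ccccc7)c3c2O[C@H](c2ccc(OCc7ccccc7)c(OCc7ccccc7)c2)[C@H](OCc7ccccc7)C3)c2c(OCc7ccccc7)cc(OCc7ccccc7)c([C@H]3c4c(OCc7ccccc7)cc(OCc7ccccc7)cc4O[C@H](c4cc(OCc7ccccc7)c(OCc7ccccc7)c(OCc7ccccc7)c4)[C@@H]3OCc7ccccc7)c2O[C@@H]1c1cc(OCc7ccccc7)c(OCc7ccccc7)c(OCc7ccccc7)c1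
F5 | step 16 | aryl ketone, 24 with C=O in place of the carbinol CH(OH) | O[C@@H]1[C@@H](c2c(OCc7ccccc7)cc(OCc7ccccc7)c3c2O[C@H](c2ccc(OCc7ccccc7)c(OCc7ccccc7)c2)[C@H](OCc7ccccc7)C3)c2c(OCc7ccccc7)cc(OCc7ccccc7)c([C@H]3c4c(OCc7ccccc7)cc(OCc7ccccc7)c(C(=O)[C@@H](OCc7ccccc7)[C@H](Oc5cc(OCc7ccccc7)cc(OCc7ccccc7)c5)c5cc(OCc7ccccc7)c(OCc7ccccc7)c(OCc7ccccc7)c5)c4O[C@H](c4cc(OCc7ccccc7)c(OCc7ccccc7)c(OCc7ccccc7)c4)[C@@H]3OCc7ccccc7)c2O[C@@H]1c1cc(OCc7ccccc7)c(OCc7ccccc7)c(OCc7ccccc7)c1
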